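**Strategy.** The target is disconnected between the carboxyl-bearing methine (C-1 of the undecyl chain, alpha to its CO2H and attached to the quaternary C-2 of the oxolanone ring) and the first chain CH2. With chain C-3/C-4 unsaturated, this methine becomes the alpha-carbon of a gamma,delta-unsaturated acid, so an Ireland–Claisen rearrangement forms the bond. The precursor is the ester of a malic-acid-derived dioxolanone acetic acid (quaternary centre already set) with an (S)-alk-1-en-3-ol carrying the chain. Rearrangement through a chair transfers the carbinol chirality to the methine and releases the free acid. Hydrogenation, regioselective (R)-malate acylation and acidolysis with lactonization finish the synthesis.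

Key step: step 8

Remark: the choice of the (S)-carbinol in 9 assumes that kinetic enolization of 10 (LiN(iPr)2, Me3SiCl, THF) gives the E(O) ketene acetal (quaternary carbon cis to the allyloxy oxygen); with the opposite geometry the (R)-carbinol would be needed.

**Route**

Step 1
Reactants: 1 (R)-malic acid
Product: 2 2-[(2R,4R)-2-tert-butyl-5-oxo-1,3-dioxolan-4-yl]acetic acid (cis)
Conditions: pivalaldehyde, TsOH·H2O (cat.), H2SO4 (cat.), pentane, reflux, Dean–Stark trap; recrystallization
Reagents that add atoms: pivalaldehyde, CC(C)(C)C=O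
Why: Acid-catalysed acetalization of the alpha-hydroxy acid unit under thermodynamic control should give the five-membered dioxolanone with tert-butyl cis to the carboxymethyl arm; the malic acid centre is untouched, the acetal centre (R) is set relative to it, and crystallization should remove the minor trans isomer.

Step 2
Reactants: 2 2-[(2R,4R)-2-tert-butyl-5-oxo-1,3-dioxolan-4-yl]acetic acid
Product: 4 2-[(2R,4R)-4-(3-tert-butoxy-3-oxopropyl)-2-tert-butyl-5-oxo-1,3-dioxolan-4-yl]acetic acid, via dilithium enolate carboxylate 3 (not isolated)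
Conditions: LiN(SiMe3)2 (2.2 equiv), THF, −78 °C; tert-butyl acrylate (1.1 equiv), −78 °C; 1 M HCl
Reagents that add atoms: tert-butyl acrylate, C=CC(=O)OC(C)(C)C
Why: Michael addition of the dioxolanone enolate (self-regeneration of the stereocentre): the carboxylate shields the exocyclic CH2 from deprotonation, and the acrylate should enter trans to the tert-butyl group, so the quaternary centre (R) forms with overall retention.

Step 3
Reactants: 5 octane-1,8-diol
Product: 6 8-(benzyloxy)octan-1-ol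
Conditions: NaH (1.0 equiv), benzyl bromide (1.0 equiv), THF/DMF, 0 °C → rt (diol in excess)
Reagents that add atoms: benzyl bromide, BrCc1ccccc1
Why: Williamson ether synthesis on a symmetric diol, with excess diol limiting double benzylation.

Step 4
Reactants: 6 8-(benzyloxy)octan-1-ol
Product: 7 8-(benzyloxy)octanal
Conditions: TEMPO (cat.), PhI(OAc)2, CH2Cl2, rt
Reagents that add atoms: none
Why: TEMPO-catalysed oxidation of a primary alcohol should stop at the aldehyde and leave the benzyl ether intact.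

Step 5
Reactants: 7 8-(benzyloxy)octanal
Product: 8 rac-10-(benzyloxy)dec-1-en-3-ol
Conditions: CH2=CHMgBr, THF, −78 → 0 °C; aq. NH4Cl
Reagents that add atoms: vinylmagnesium bromide, C=C[Mg]Br
Why: Grignard 1,2-addition to the aldehyde gives the racemic alk-1-en-3-ol.

Step 6
Reactants: 8 rac-10-(benzyloxy)dec-1-en-3-ol
Product: 9 (3S)-10-(benzyloxy)dec-1-en-3-ol
Conditions: Ti(OiPr)4, D-(−)-diisopropyl tartrate, t-BuOOH (0.6 equiv), 4 Å molecular sieves, CH2Cl2, −20 °C
Reagents that add atoms: none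
Why: Sharpless kinetic resolution: with the D-(−)-tartrate the (R)-alcohol should be epoxidized faster (to the erythro epoxy alcohol), so the (S)-alcohol is recovered enantioenriched.

Step 7
Reactants: 4 2-[(2R,4R)-4-(3-tert-butoxy-3-oxopropyl)-2-tert-butyl-5-oxo-1,3-dioxolan-4-yl]acetic acid; 9 (3S)-10-(benzyloxy)dec-1-en-3-ol
Product: 10 (3S)-10-(benzyloxy)dec-1-en-3-yl 2-[(2R,4R)-4-(3-tert-butoxy-3-oxopropyl)-2-tert-butyl-5-oxo-1,3-dioxolan-4-yl]acetate
Conditions: DCC, DMAP (cat.), CH2Cl2, 0 °C → rt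
Reagents that add atoms: none
Why: Steglich esterification acylates the carbinol oxygen, so the (S)-centre is retained and no other group in either fragment is touched.

Step 8
Reactants: 10 (3S)-10-(benzyloxy)dec-1-en-3-yl 2-[(2R,4R)-4-(3-tert-butoxy-3-oxopropyl)-2-tert-butyl-5-oxo-1,3-dioxolan-4-yl]acetate
Product: 13 (2S,4E)-12-(benzyloxy)-2-[(2R,4R)-4-(3-tert-butoxy-3-oxopropyl)-2-tert-butyl-5-oxo-1,3-dioxolan-4-yl]dodec-4-enoic acid, via bis(silyl ketene acetal) 11 (not isolated), via trimethylsilyl ester 12 (not isolated)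
Conditions: Me3SiCl (4 equiv), then LiN(iPr)2 (3 equiv), THF, −78 °C (in situ silylation); −78 °C → rt, then 45 °C; 1 M HCl
Reagents that add atoms: none
Why: Excess LiN(iPr)2 in the presence of Me3SiCl converts both ester arms of 10 into O-silyl ketene acetals (11; E(O) geometry at the allyl ester arm), and on warming only the allyl ester arm undergoes the concerted suprafacial [3,3]-sigmatropic shift through a chair transition state, forming the bond between the acid alpha-carbon and the vinyl CH2 terminus as the allylic C–O bond breaks; acidic work-up hydrolyses silyl ester 12 and restores the tert-butyl ester. The closest known reaction type is the Ireland–Claisen rearrangement of esters of enantioenriched alk-1-en-3-ols with 1,3-chirality transfer. No ring is closed; the six-membered array exists only in the transition state. The new stereocentre (alpha-carbon, S) is controlled by the (S)-carbinol centre, whose chain takes the equatorial position of the chair and so fixes which face of the E(O) ketene acetal meets the vinyl terminus; the carbinol centre is consumed and reappears as the E-alkene, which step 9 removes. The quaternary dioxolanone centre is untouched, and any facial bias it exerts is taken to be subordinate to the chair preference. The step needs enolization without beta-elimination of the acetal oxygen or Dieckmann condensation (secured by in situ silylation at −78 °C and the poor leaving-group ability of the acetal oxygen), a single ketene acetal geometry (kinetic conditions in THF, bulky alpha-substituent) and chair over boat (usual for acyclic allyl esters).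

Step 9
Reactants: 13 (2S,4E)-12-(benzyloxy)-2-[(2R,4R)-4-(3-tert-butoxy-3-oxopropyl)-2-tert-butyl-5-oxo-1,3-dioxolan-4-yl]dodec-4-enoic acid
Product: 14 (2S)-2-[(2R,4R)-4-(3-tert-butoxy-3-oxopropyl)-2-tert-butyl-5-oxo-1,3-dioxolan-4-yl]-12-hydroxydodecanoic acid
Conditions: H2 (1 atm), Pd/C, EtOH/EtOAc, rt
Reagents that add atoms: none
Why: Catalytic hydrogenation should saturate the disubstituted alkene and hydrogenolyse the benzyl ether in one operation, leaving the acetal, the tert-butyl ester and both stereocentres unchanged.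

Step 10
Reactants: 14 (2S)-2-[(2R,4R)-4-(3-tert-butoxy-3-oxopropyl)-2-tert-butyl-5-oxo-1,3-dioxolan-4-yl]-12-hydroxydodecanoic acid; 1 (R)-malic acid
Product: 17 (2S)-2-[(2R,4R)-4-(3-tert-butoxy-3-oxopropyl)-2-tert-butyl-5-oxo-1,3-dioxolan-4-yl]-12-{[(2R)-3-carboxy-2-hydroxypropanoyl]oxy}dodecanoic acid, via trifluoroacetylmalic anhydride 15 (not isolated), via O-trifluoroacetyl ester 16 (not isolated)
Conditions: 1, (CF3CO)2O, 0 °C → rt, then evaporation; 14, THF, 0 °C → rt; then H2O/THF, rt
Reagents that add atoms: none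
Why: Alcoholysis of O-trifluoroacetylmalic anhydride should occur at the carbonyl next to the acyloxy-bearing carbon, giving the malate 1-ester with a free 4-carboxyl; the labile trifluoroacetate is cleaved on aqueous work-up and the malate centre is not involved.

Step 11
Reactants: 17 (2S)-2-[(2R,4R)-4-(3-tert-butoxy-3-oxopropyl)-2-tert-butyl-5-oxo-1,3-dioxolan-4-yl]-12-{[(2R)-3-carboxy-2-hydroxypropanoyl]oxy}dodecanoic acid
Product: 19 (2R)-2-[(1S)-1-carboxy-11-{[(2R)-3-carboxy-2-hydroxypropanoyl]oxy}undecyl]-5-oxooxolane-2-carboxylic acid (target), via open-chain hydroxy acid 18 (not isolated)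
Conditions: CF3CO2H/H2O (9:1), rt; concentration from toluene, 40 °C
Reagents that add atoms: none
Why: Acidolysis should cleave the tert-butyl ester and hydrolyse the dioxolanone, and the liberated tertiary hydroxyl should lactonize onto the propanoic acid arm (5-exo-trig) to close the oxolanone ring; no stereocentre is involved and the primary malate ester should survive.

**Compound list**

1 | (R)-malic acid | O=C(O)C[C@@H](O)C(=O)O | starting material
2 | 2-[(2R,4R)-2-tert-butyl-5-oxo-1,3-dioxolan-4-yl]acetic acid | CC(C)(C)[C@@H]1O[C@H](CC(=O)O)C(=O)O1 | intermediate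
3 | dilithium salt of 2, deprotonated at the carboxyl group and at ring C-4 (enolate carboxylate, acetal centre unchanged) | CC(C)(C)[C@@H]1OC(CC(=O)[O-])=C([O-])O1.[Li+].[Li+] | intermediate
4 | 2-[(2R,4R)-4-(3-tert-butoxy-3-oxopropyl)-2-tert-butyl-5-oxo-1,3-dioxolan-4-yl]acetic acid | CC(C)(C)[C@@H]1O[C@@](CC(=O)O)(CCC(=O)OC(C)(C)C)C(=O)O1 | intermediate
5 | octane-1,8-diol | OCCCCCCCCO | starting material
6 | 8-(benzyloxy)octan-1-ol | OCCCCCCCCOCc1ccccc1 | intermediate
7 | 8-(benzyloxy)octanal | O=CCCCCCCCOCc1ccccc1 | intermediate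
8 | rac-10-(benzyloxy)dec-1-en-3-ol | C=CC(O)CCCCCCCOCc1ccccc1 | intermediate
9 | (3S)-10-(benzyloxy)dec-1-en-3-ol | C=C[C@@H](O)CCCCCCCOCc1ccccc1 | intermediate
10 | (3S)-10-(benzyloxy)dec-1-en-3-yl 2-[(2R,4R)-4-(3-tert-butoxy-3-oxopropyl)-2-tert-butyl-5-oxo-1,3-dioxolan-4-yl]acetate | CC(C)(C)[C@@H]1O[C@@](CC(=O)O[C@H](C=C)CCCCCCCOCc2ccccc2)(CCC(=O)OC(C)(C)C)C(=O)O1 | intermediate
11 | bis(O-trimethylsilyl ketene acetal) of 10: E-configured at the allyl ester arm, tert-butyl ester arm also silylated | CC(C)(C)[C@@H]1O[C@@](/C=C(/O[Si](C)(C)C)O[C@H](C=C)CCCCCCCOCc2ccccc2)(CC=C(O[Si](C)(C)C)OC(C)(C)C)C(=O)O1 | intermediate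
12 | trimethylsilyl ester of 13, tert-butyl ester arm still as its O-silyl ketene acetal | CC(C)(C)[C@@H]1O[C@@]([C@@H](C(=O)O[Si](C)(C)C)C/C=C/CCCCCCCOCc2ccccc2)(CC=C(O[Si](C)(C)C)OC(C)(C)C)C(=O)O1 | intermediate
13 | (2S,4E)-12-(benzyloxy)-2-[(2R,4R)-4-(3-tert-butoxy-3-oxopropyl)-2-tert-butyl-5-oxo-1,3-dioxolan-4-yl]dodec-4-enoic acid | CC(C)(C)[C@@H]1O[C@@]([C@@H](C(=O)O)C/C=C/CCCCCCCOCc2ccccc2)(CCC(=O)OC(C)(C)C)C(=O)O1 | intermediate
14 | (2S)-2-[(2R,4R)-4-(3-tert-butoxy-3-oxopropyl)-2-tert-butyl-5-oxo-1,3-dioxolan-4-yl]-12-hydroxydodecanoic acid | CC(C)(C)[C@@H]1O[C@@]([C@@H](C(=O)O)CCCCCCCCCCO)(CCC(=O)OC(C)(C)C)C(=O)O1 | intermediate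
15 | (3R)-2,5-dioxooxolan-3-yl trifluoroacetate ((R)-O-trifluoroacetylmalic anhydride) | O=C1C[C@@H](OC(=O)C(F)(F)F)C(=O)O1 | intermediate
16 | O-trifluoroacetyl derivative of 17 (trifluoroacetate on the malate hydroxyl) | CC(C)(C)[C@@H]1O[C@@]([C@@H](C(=O)O)CCCCCCCCCCOC(=O)[C@H](OC(=O)C(F)(F)F)CC(=O)O)(CCC(=O)OC(C)(C)C)C(=O)O1 | intermediate
17 | (2S)-2-[(2R,4R)-4-(3-tert-butoxy-3-oxopropyl)-2-tert-butyl-5-oxo-1,3-dioxolan-4-yl]-12-{[(2R)-3-carboxy-2-hydroxypropanoyl]oxy}dodecanoic acid | CC(C)(C)[C@@H]1O[C@@]([C@@H](C(=O)O)CCCCCCCCCCOC(=O)[C@H](O)CC(=O)O)(CCC(=O)OC(C)(C)C)C(=O)O1 | intermediate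
18 | (2R)-2-[(1S)-1-carboxy-11-{[(2R)-3-carboxy-2-hydroxypropanoyl]oxy}undecyl]-2-hydroxypentanedioic acid | O=C(O)C[C@@H](O)C(=O)OCCCCCCCCCC[C@H](C(=O)O)[C@@](O)(C(=O)O)CCC(=O)O | intermediate
19 | (2R)-2-[(1S)-1-carboxy-11-{[(2R)-3-carboxy-2-hydroxypropanoyl]oxy}undecyl]-5-oxooxolane-2-carboxylic acid | O=C(O)C[C@@H](O)C(=O)OCCCCCCCCCC[C@H](C(=O)O)[C@@]1(C(=O)O)CCC(=O)O1 | target

**Step count and risks**

Total step count: 11. Longest linear sequence: 9 steps (steps 3 to 11, from octane-1,8-diol); the malic acid branch contributes steps 1 and 2 and joins at step 7.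

Steps most likely to fail:

1. Step 8. The ester enolate may lose the acetal oxygen by beta-elimination before it is silylated, the two ester arms may undergo Dieckmann condensation, or enolization may give a mixture of ketene acetal geometries and so erode the chirality transfer. In that case the order of events is reversed and the same bond is made by a Fráter–Seebach alkylation, which has the required anti sense. The fallback sets out from 1 and from racemic 8 (no resolution needed) and returns at 13. Compound 1 is esterified (MeOH, SOCl2) to dimethyl (R)-malate F1. Alcohol 8 is converted with PBr3 (Et2O, 0 °C, allylic transposition) into (E)-1-bromo-10-(benzyloxy)dec-2-ene F2. The dianion of F1 (LiN(iPr)2, 2.1 equiv, THF, −78 → −20 °C) is alkylated by F2 to give dimethyl (2R,3S)-3-[(2E)-10-(benzyloxy)dec-2-en-1-yl]-2-hydroxybutanedioate F3. Saponification (LiOH, THF/H2O) gives (2R,3S)-3-[(2E)-10-(benzyloxy)dec-2-en-1-yl]-2-hydroxybutanedioic acid F4. Acetalization with pivalaldehyde (TsOH·H2O, H2SO4 cat., pentane, reflux) gives (2S,4E)-12-(benzyloxy)-2-[(2R,4R)-2-tert-butyl-5-oxo-1,3-dioxolan-4-yl]dodec-4-enoic acid F5. Its dianion (LiN(SiMe3)2, 2.2 equiv, THF, −78 °C) adds to tert-butyl acrylate trans to the tert-butyl group, which gives 13.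

2. Step 2. The acrylate may oligomerize anionically, or the dioxolanone enolate may decompose before it adds. In that case the three-carbon arm is introduced by allylation of the same dianion and oxidized afterwards. The fallback sets out from 2 and returns at 4. The dianion of 2 (LiN(SiMe3)2, 2.2 equiv, THF, −78 °C) is alkylated with allyl bromide to give 2-[(2R,4R)-2-tert-butyl-5-oxo-4-(prop-2-en-1-yl)-1,3-dioxolan-4-yl]acetic acid F6. Benzyl bromide and K2CO3 in DMF give benzyl 2-[(2R,4R)-2-tert-butyl-5-oxo-4-(prop-2-en-1-yl)-1,3-dioxolan-4-yl]acetate F7. Hydroboration with 9-BBN and buffered oxidation (NaBO3·4H2O) give benzyl 2-[(2R,4R)-2-tert-butyl-4-(3-hydroxypropyl)-5-oxo-1,3-dioxolan-4-yl]acetate F8. TEMPO/PhI(OAc)2 in MeCN/H2O oxidizes it to 3-[(2R,4R)-4-(2-benzyloxy-2-oxoethyl)-2-tert-butyl-5-oxo-1,3-dioxolan-4-yl]propanoic acid F9. tert-Butyl 2,2,2-trichloroacetimidate gives benzyl 2-[(2R,4R)-4-(3-tert-butoxy-3-oxopropyl)-2-tert-butyl-5-oxo-1,3-dioxolan-4-yl]acetate F10. Hydrogenolysis of the benzyl ester (H2, Pd/C, EtOAc) gives 4.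

3. Step 10. The anhydride may transfer its acyl group to the free carboxylic acid of 14 (mixed anhydrides, oligomeric esters), consuming material and complicating the regioselective ester formation. In that case the acid is masked before the chain oxygen is released. The fallback sets out from 13 and returns at the target 19. tert-Butyl 2,2,2-trichloroacetimidate converts 13 into tert-butyl (2S,4E)-12-(benzyloxy)-2-[(2R,4R)-4-(3-tert-butoxy-3-oxopropyl)-2-tert-butyl-5-oxo-1,3-dioxolan-4-yl]dodec-4-enoate F11. Hydrogenation (H2, Pd/C) gives tert-butyl (2S)-2-[(2R,4R)-4-(3-tert-butoxy-3-oxopropyl)-2-tert-butyl-5-oxo-1,3-dioxolan-4-yl]-12-hydroxydodecanoate F12, which has no free acid. Opening of anhydride 15 by F12 and aqueous cleavage of the trifluoroacetate give the (R)-malic acid 1-ester of F12 with free 4-carboxyl and hydroxyl F13. CF3CO2H/H2O then removes both tert-butyl esters and the acetal with lactonization to give 19.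

**Further compounds**

F1 | step 8 | dimethyl (R)-malate | COC(=O)C[C@@H](O)C(=O)OC
F2 | step 8 | (E)-1-bromo-10-(benzyloxy)dec-2-ene | BrC/C=C/CCCCCCCOCc1ccccc1
F3 | step 8 | dimethyl (2R,3S)-3-[(2E)-10-(benzyloxy)dec-2-en-1-yl]-2-hydroxybutanedioate | COC(=O)[C@H](O)[C@H](C/C=C/CCCCCCCOCc1ccccc1)C(=O)OC
F4 | step 8 | (2R,3S)-3-[(2E)-10-(benzyloxy)dec-2-en-1-yl]-2-hydroxybutanedioic acid | O=C(O)[C@H](O)[C@H](C/C=C/CCCCCCCOCc1ccccc1)C(=O)O
F5 | step 8 | (2S,4E)-12-(benzyloxy)-2-[(2R,4R)-2-tert-butyl-5-oxo-1,3-dioxolan-4-yl]dodec-4-enoic acid | CC(C)(C)[C@@H]1O[C@H]([C@@H](C(=O)O)C/C=C/CCCCCCCOCc2ccccc2)C(=O)O1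
F6 | step 2 | 2-[(2R,4R)-2-tert-butyl-5-oxo-4-(prop-2-en-1-yl)-1,3-dioxolan-4-yl]acetic acid | CC(C)(C)[C@@H]1O[C@@](CC(=O)O)(CC=C)C(=O)O1
F7 | step 2 | benzyl 2-[(2R,4R)-2-tert-butyl-5-oxo-4-(prop-2-en-1-yl)-1,3-dioxolan-4-yl]acetate | CC(C)(C)[C@@H]1O[C@@](CC(=O)OCc2ccccc2)(CC=C)C(=O)O1
F8 | step 2 | benzyl 2-[(2R,4R)-2-tert-butyl-4-(3-hydroxypropyl)-5-oxo-1,3-dioxolan-4-yl]acetate | CC(C)(C)[C@@H]1O[C@@](CC(=O)OCc2ccccc2)(CCCO)C(=O)O1
F9 | step 2 | 3-[(2R,4R)-4-(2-benzyloxy-2-oxoethyl)-2-tert-butyl-5-oxo-1,3-dioxolan-4-yl]propanoic acid | CC(C)(C)[C@@H]1O[C@@](CC(=O)OCc2ccccc2)(CCC(=O)O)C(=O)O1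
F10 | step 2 | benzyl 2-[(2R,4R)-4-(3-tert-butoxy-3-oxopropyl)-2-tert-butyl-5-oxo-1,3-dioxolan-4-yl]acetate | CC(C)(C)[C@@H]1O[C@@](CC(=O)OCc2ccccc2)(CCC(=O)OC(C)(C)C)C(=O)O1
F11 | step 10 | tert-butyl (2S,4E)-12-(benzyloxy)-2-[(2R,4R)-4-(3-tert-butoxy-3-oxopropyl)-2-tert-butyl-5-oxo-1,3-dioxolan-4-yl]dodec-4-enoate | CC(C)(C)[C@@H]1O[C@@]([C@@H](C(=O)OC(C)(C)C)C/C=C/CCCCCCCOCc2ccccc2)(CCC(=O)OC(C)(C)C)C(=O)O1
F12 | step 10 | tert-butyl (2S)-2-[(2R,4R)-4-(3-tert-butoxy-3-oxopropyl)-2-tert-butyl-5-oxo-1,3-dioxolan-4-yl]-12-hydroxydodecanoate | CC(C)(C)[C@@H]1O[C@@]([C@@H](C(=O)OC(C)(C)C)CCCCCCCCCCO)(CCC(=O)OC(C)(C)C)C(=O)O1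
F13 | step 10 | (R)-malic acid 1-ester of F12 (free 4-carboxyl and hydroxyl) | CC(C)(C)[C@@H]1O[C@@]([C@@H](C(=O)OC(C)(C)C)CCCCCCCCCCOC(=O)[C@H](O)CC(=O)O)(CCC(=O)OC(C)(C)C)C(=O)O1
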